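**Retrosynthetic overview**
- The target comes from global desilylation of a bis-silyl (E)-allylic alcohol; the E-alkene comes from hydroxyl-directed trans-hydroalumination of a propargylic alcohol.
- C1′ (side-chain carbinol) is set by catalyst-controlled transfer hydrogenation of an ynone. The ynone is disconnected at C1′–C2′ into a tetralin-1-carbaldehyde and a 4-silyloxyphenylacetylene (from 4-iodophenol by Sonogashira coupling).
- The aldehyde comes from a cis-β-hydroxy ester whose C1 and C2 centres are set together by a ketoreductase-catalysed dynamic kinetic reduction of a racemising β-keto ester.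
- The β-keto ester comes from C1-methoxycarbonylation of 6,7-dimethoxy-2-tetralone.
- No ring is built: rings A and B (the tetralin) are carried intact from the tetralone, and the phenol ring from 4-iodophenol.

Assumption: a ketoreductase with anti-Prelog, cis-(1S,2R) selectivity for 2 is found by a routine screen of a commercial panel of enantiocomplementary enzymes; 1 and 7 are bought.

**Route**

Step 1
Reactants: 1 6,7-dimethoxy-3,4-dihydronaphthalen-2(1H)-one (6,7-dimethoxy-2-tetralone)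
Product: 2 methyl 6,7-dimethoxy-2-oxo-1,2,3,4-tetrahydronaphthalene-1-carboxylate (racemic; mostly enol form)
Conditions: NaH (2.2 equiv), (MeO)2CO (3 equiv), THF, reflux, N2; then aq. HCl, 0 °C
Reagents that add atoms: dimethyl carbonate, COC(=O)OC
Why: Claisen-type C-methoxycarbonylation of the thermodynamically favoured benzylic, arene-conjugated sodium enolate at C1, driven by formation of the stabilised β-keto ester enolate.

Step 2
Reactants: 2 methyl 6,7-dimethoxy-2-oxo-1,2,3,4-tetrahydronaphthalene-1-carboxylate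
Product: 3 methyl (1S,2R)-2-hydroxy-6,7-dimethoxy-1,2,3,4-tetrahydronaphthalene-1-carboxylate (cis)
Conditions: ketoreductase (NADPH-dependent alcohol dehydrogenase class, anti-Prelog), NADP+ (cat.), i-PrOH (10 vol%), K2HPO4/KH2PO4 buffer pH 7.0, MgSO4 (2 mM), DMSO (5 vol%), 30 °C
Reagents that add atoms: none
Why: Biocatalytic asymmetric reduction with dynamic kinetic resolution: 2 racemises through its enol at pH 7 while the ketoreductase reduces only the (1S)-keto form on the anti-Prelog face, setting C1 (S) and C2 (R) together as the cis-hydroxy ester.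

Step 3
Reactants: 3 methyl (1S,2R)-2-hydroxy-6,7-dimethoxy-1,2,3,4-tetrahydronaphthalene-1-carboxylate
Product: 4 methyl (1S,2R)-2-[(tert-butyldimethylsilyl)oxy]-6,7-dimethoxy-1,2,3,4-tetrahydronaphthalene-1-carboxylate
Conditions: TBSOTf (1.3 equiv), 2,6-lutidine (2 equiv), CH2Cl2, −78 → 0 °C
Reagents that add atoms: tert-butyldimethylsilyl trifluoromethanesulfonate, CC(C)(C)[Si](C)(C)OS(=O)(=O)C(F)(F)F
Why: Silyl ether formation with a weak hindered base does not enolise the ester, and it blocks retro-aldol and alkoxide chemistry in the following steps.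

Step 4
Reactants: 4 methyl (1S,2R)-2-[(tert-butyldimethylsilyl)oxy]-6,7-dimethoxy-1,2,3,4-tetrahydronaphthalene-1-carboxylate
Product: 5 [(1R,2R)-2-[(tert-butyldimethylsilyl)oxy]-6,7-dimethoxy-1,2,3,4-tetrahydronaphthalen-1-yl]methanol (cis)
Conditions: i-Bu2AlH (3 equiv), CH2Cl2, −78 → −20 °C; aq. potassium sodium tartrate (KNaC4H4O6)
Reagents that add atoms: none
Why: Hydride reduction of the ester to the primary alcohol involves no enolisation, so C1 is untouched; its descriptor changes to R only because the CIP priorities change.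

Step 5
Reactants: 5 [(1R,2R)-2-[(tert-butyldimethylsilyl)oxy]-6,7-dimethoxy-1,2,3,4-tetrahydronaphthalen-1-yl]methanol
Product: 6 (1S,2R)-2-[(tert-butyldimethylsilyl)oxy]-6,7-dimethoxy-1,2,3,4-tetrahydronaphthalene-1-carbaldehyde
Conditions: Dess–Martin periodinane (1.3 equiv), pyridine (3 equiv), CH2Cl2, 0 °C → rt; used at once without chromatography
Reagents that add atoms: none
Why: Dess–Martin oxidation under buffered, non-enolising conditions gives the configurationally labile α-aryl aldehyde without epimerisation at C1 or loss of silanol.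

Step 6
Reactants: 7 4-iodophenol
Product: 8 (4-iodophenoxy)tri(propan-2-yl)silane
Conditions: TIPSCl (1.1 equiv), imidazole (2 equiv), DMF, rt
Reagents that add atoms: triisopropylsilyl chloride, CC(C)[Si](Cl)(C(C)C)C(C)C
Why: Imidazole-promoted silylation gives a hindered aryl silyl ether that withstands the organolithium, hydride and mild base steps and is removed by fluoride at the end.

Step 7
Reactants: 8 (4-iodophenoxy)tri(propan-2-yl)silane
Product: 9 trimethyl[(4-{[tri(propan-2-yl)silyl]oxy}phenyl)ethynyl]silane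
Conditions: ethynyltrimethylsilane (1.2 equiv), PdCl2(PPh3)2 (2 mol%), CuI (4 mol%), Et3N, THF, rt
Reagents that add atoms: ethynyltrimethylsilane, C#C[Si](C)(C)C
Why: Sonogashira coupling of an aryl iodide with a terminal alkyne proceeds at room temperature under palladium/copper co-catalysis.

Step 8
Reactants: 9 trimethyl[(4-{[tri(propan-2-yl)silyl]oxy}phenyl)ethynyl]silane
Product: 10 (4-ethynylphenoxy)tri(propan-2-yl)silane
Conditions: K2CO3 (0.2 equiv), MeOH/CH2Cl2 (1:1), 0 °C → rt, 45 min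
Reagents that add atoms: none
Why: Methoxide-catalysed protodesilylation cleaves the alkynyl C–SiMe3 bond much faster than the hindered aryl O–Si(i-Pr)3 bond.

Step 9
Reactants: 10 (4-ethynylphenoxy)tri(propan-2-yl)silane; 6 (1S,2R)-2-[(tert-butyldimethylsilyl)oxy]-6,7-dimethoxy-1,2,3,4-tetrahydronaphthalene-1-carbaldehyde
Product: 12 (1RS)-1-[(1R,2R)-2-[(tert-butyldimethylsilyl)oxy]-6,7-dimethoxy-1,2,3,4-tetrahydronaphthalen-1-yl]-3-(4-{[tri(propan-2-yl)silyl]oxy}phenyl)prop-2-yn-1-ol (both C1′ epimers), via lithium acetylide 11 (not isolated)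
Conditions: 10 (1.5 equiv), n-BuLi (1.45 equiv), THF, −78 °C, 30 min; then 6, −78 °C, 1 h; AcOH then sat. aq. NH4Cl at −78 °C
Reagents that add atoms: none
Why: 1,2-Addition of a lithium acetylide to the aldehyde at −78 °C outruns enolisation; the C1′ configuration is irrelevant here because it is erased in step 10.

Step 10
Reactants: 12 (1RS)-1-[(1R,2R)-2-[(tert-butyldimethylsilyl)oxy]-6,7-dimethoxy-1,2,3,4-tetrahydronaphthalen-1-yl]-3-(4-{[tri(propan-2-yl)silyl]oxy}phenyl)prop-2-yn-1-ol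
Product: 13 1-[(1S,2R)-2-[(tert-butyldimethylsilyl)oxy]-6,7-dimethoxy-1,2,3,4-tetrahydronaphthalen-1-yl]-3-(4-{[tri(propan-2-yl)silyl]oxy}phenyl)prop-2-yn-1-one
Conditions: Dess–Martin periodinane (1.3 equiv), pyridine (3 equiv), CH2Cl2, 0 °C; rapid filtration through silica
Reagents that add atoms: none
Why: Dess–Martin oxidation converts both propargylic epimers into one ynone under neutral conditions that leave the acidic C1–H alone.

Step 11
Reactants: 13 1-[(1S,2R)-2-[(tert-butyldimethylsilyl)oxy]-6,7-dimethoxy-1,2,3,4-tetrahydronaphthalen-1-yl]-3-(4-{[tri(propan-2-yl)silyl]oxy}phenyl)prop-2-yn-1-one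
Product: 14 (1R)-1-[(1R,2R)-2-[(tert-butyldimethylsilyl)oxy]-6,7-dimethoxy-1,2,3,4-tetrahydronaphthalen-1-yl]-3-(4-{[tri(propan-2-yl)silyl]oxy}phenyl)prop-2-yn-1-ol
Conditions: Ru[(R,R)-TsNCH(Ph)CH(Ph)NH](p-cymene) (3 mol%), i-PrOH, rt, 2–4 h
Reagents that add atoms: none
Why: Noyori–Ikariya asymmetric transfer hydrogenation of the ynone is catalyst-controlled and base-free; the (R,R)-catalyst places the alkynyl group where an aryl group sits in aryl ketones and gives the (R)-propargylic alcohol at C1′ without epimerising C1.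

Step 12
Reactants: 14 (1R)-1-[(1R,2R)-2-[(tert-butyldimethylsilyl)oxy]-6,7-dimethoxy-1,2,3,4-tetrahydronaphthalen-1-yl]-3-(4-{[tri(propan-2-yl)silyl]oxy}phenyl)prop-2-yn-1-ol
Product: 15 (1S,2E)-1-[(1R,2R)-2-[(tert-butyldimethylsilyl)oxy]-6,7-dimethoxy-1,2,3,4-tetrahydronaphthalen-1-yl]-3-(4-{[tri(propan-2-yl)silyl]oxy}phenyl)prop-2-en-1-ol
Conditions: NaAlH2(OCH2CH2OCH3)2 (Red-Al, 2.5 equiv), THF, 0 °C → rt; aq. potassium sodium tartrate (KNaC4H4O6)
Reagents that add atoms: none
Why: Alkoxide-directed trans-hydroalumination of the propargylic alcohol followed by protonolysis of the vinyl–aluminium bond gives only the E-alkene; C1′ is untouched and becomes S only by a change in CIP priorities.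

Step 13
Reactants: 15 (1S,2E)-1-[(1R,2R)-2-[(tert-butyldimethylsilyl)oxy]-6,7-dimethoxy-1,2,3,4-tetrahydronaphthalen-1-yl]-3-(4-{[tri(propan-2-yl)silyl]oxy}phenyl)prop-2-en-1-ol
Product: 16 (1S,2R)-1-[(1S,2E)-1-hydroxy-3-(4-hydroxyphenyl)prop-2-en-1-yl]-6,7-dimethoxy-1,2,3,4-tetrahydronaphthalen-2-ol (target)
Conditions: n-Bu4NF (4 equiv), AcOH (4 equiv), THF, 0 °C → rt; pH 7 phosphate work-up
Reagents that add atoms: none
Why: Fluoride-mediated global desilylation removes both silyl ethers under buffered, non-acidic conditions, so the ionisation-prone 4-hydroxycinnamyl-type alcohol is not exposed to acid.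

**Compound list**
1 | 6,7-dimethoxy-3,4-dihydronaphthalen-2(1H)-one | COc1cc2c(cc1OC)CC(=O)CC2 | starting material
2 | methyl 6,7-dimethoxy-2-oxo-1,2,3,4-tetrahydronaphthalene-1-carboxylate (racemic, enolisable) | COc1cc2c(cc1OC)C(C(=O)OC)C(=O)CC2 | intermediate
3 | methyl (1S,2R)-2-hydroxy-6,7-dimethoxy-1,2,3,4-tetrahydronaphthalene-1-carboxylate | COc1cc2c(cc1OC)[C@H](C(=O)OC)[C@H](O)CC2 | intermediate
4 | methyl (1S,2R)-2-[(tert-butyldimethylsilyl)oxy]-6,7-dimethoxy-1,2,3,4-tetrahydronaphthalene-1-carboxylate | COc1cc2c(cc1OC)[C@H](C(=O)OC)[C@H](O[Si](C)(C)C(C)(C)C)CC2 | intermediate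
5 | [(1R,2R)-2-[(tert-butyldimethylsilyl)oxy]-6,7-dimethoxy-1,2,3,4-tetrahydronaphthalen-1-yl]methanol | COc1cc2c(cc1OC)[C@H](CO)[C@H](O[Si](C)(C)C(C)(C)C)CC2 | intermediate
6 | (1S,2R)-2-[(tert-butyldimethylsilyl)oxy]-6,7-dimethoxy-1,2,3,4-tetrahydronaphthalene-1-carbaldehyde | COc1cc2c(cc1OC)[C@H](C=O)[C@H](O[Si](C)(C)C(C)(C)C)CC2 | intermediate
7 | 4-iodophenol | Oc1ccc(I)cc1 | starting material
8 | (4-iodophenoxy)tri(propan-2-yl)silane | CC(C)[Si](Oc1ccc(I)cc1)(C(C)C)C(C)C | intermediate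
9 | trimethyl[(4-{[tri(propan-2-yl)silyl]oxy}phenyl)ethynyl]silane | CC(C)[Si](Oc1ccc(cc1)C#C[Si](C)(C)C)(C(C)C)C(C)C | intermediate
10 | (4-ethynylphenoxy)tri(propan-2-yl)silane | C#Cc1ccc(O[Si](C(C)C)(C(C)C)C(C)C)cc1 | intermediate
11 | lithium (4-{[tri(propan-2-yl)silyl]oxy}phenyl)acetylide | [Li]C#Cc1ccc(O[Si](C(C)C)(C(C)C)C(C)C)cc1 | intermediate
12 | (1RS)-1-[(1R,2R)-2-[(tert-butyldimethylsilyl)oxy]-6,7-dimethoxy-1,2,3,4-tetrahydronaphthalen-1-yl]-3-(4-{[tri(propan-2-yl)silyl]oxy}phenyl)prop-2-yn-1-ol (C1′ epimer mixture) | COc1cc2c(cc1OC)[C@H](C(O)C#Cc1ccc(O[Si](C(C)C)(C(C)C)C(C)C)cc1)[C@H](O[Si](C)(C)C(C)(C)C)CC2 | intermediate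
13 | 1-[(1S,2R)-2-[(tert-butyldimethylsilyl)oxy]-6,7-dimethoxy-1,2,3,4-tetrahydronaphthalen-1-yl]-3-(4-{[tri(propan-2-yl)silyl]oxy}phenyl)prop-2-yn-1-one | COc1cc2c(cc1OC)[C@H](C(=O)C#Cc1ccc(O[Si](C(C)C)(C(C)C)C(C)C)cc1)[C@H](O[Si](C)(C)C(C)(C)C)CC2 | intermediate
14 | (1R)-1-[(1R,2R)-2-[(tert-butyldimethylsilyl)oxy]-6,7-dimethoxy-1,2,3,4-tetrahydronaphthalen-1-yl]-3-(4-{[tri(propan-2-yl)silyl]oxy}phenyl)prop-2-yn-1-ol | COc1cc2c(cc1OC)[C@H]([C@@H](O)C#Cc1ccc(O[Si](C(C)C)(C(C)C)C(C)C)cc1)[C@H](O[Si](C)(C)C(C)(C)C)CC2 | intermediate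
15 | (1S,2E)-1-[(1R,2R)-2-[(tert-butyldimethylsilyl)oxy]-6,7-dimethoxy-1,2,3,4-tetrahydronaphthalen-1-yl]-3-(4-{[tri(propan-2-yl)silyl]oxy}phenyl)prop-2-en-1-ol | COc1cc2c(cc1OC)[C@H]([C@@H](O)/C=C/c1ccc(O[Si](C(C)C)(C(C)C)C(C)C)cc1)[C@H](O[Si](C)(C)C(C)(C)C)CC2 | intermediate
16 | (1S,2R)-1-[(1S,2E)-1-hydroxy-3-(4-hydroxyphenyl)prop-2-en-1-yl]-6,7-dimethoxy-1,2,3,4-tetrahydronaphthalen-2-ol | COc1cc2c(cc1OC)[C@H]([C@@H](O)/C=C/c1ccc(O)cc1)[C@H](O)CC2 | target

**Totals and risks**

Total step count: 13. Longest linear sequence: 10 steps (1 to 16 through steps 1–5 and 9–13).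

Three steps most likely to fail:

Step 2 (enzymatic dynamic kinetic reduction). The risk is that no enzyme in the screen gives the cis-(1S,2R) alcohol with high dr and ee; the common Prelog enzymes favour the enantiomeric cis alcohol. The fallback sets out from 2 and comes back at 3. Compound 2 is reduced with NaBH4 (MeOH, −40 °C) and the racemic cis-hydroxy ester F1 is separated from the minor trans isomer. A lipase (Burkholderia cepacia lipase or Candida antarctica lipase B, vinyl acetate, MTBE, 30 °C) then acetylates the (2R)-enantiomer selectively, as the Kazlauskas rule predicts, giving methyl (1S,2R)-2-acetoxy-6,7-dimethoxy-1,2,3,4-tetrahydronaphthalene-1-carboxylate F2. F2 is separated from the unreacted (1R,2S)-alcohol and deacetylated by the same lipase in MTBE/MeOH, which returns 3 and raises the ee further. This replaces enantioselective reduction by hydrolase-catalysed kinetic resolution, at the cost of a 50% ceiling.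

Step 9 (acetylide addition to aldehyde 6). The risk is epimerisation at C1 or loss of silanol from the α-aryl β-silyloxy aldehyde during its formation and use. The fallback sets out from 3 and comes back at 13, and it never passes through an aldehyde. Compound 3 is converted with MeNHOMe·HCl and i-PrMgCl (THF, −20 °C) into the Weinreb amide (1S,2R)-2-hydroxy-N,6,7-trimethoxy-N-methyl-1,2,3,4-tetrahydronaphthalene-1-carboxamide F3. Silylation (TBSOTf, 2,6-lutidine, CH2Cl2) gives the silyl ether (1S,2R)-2-[(tert-butyldimethylsilyl)oxy]-N,6,7-trimethoxy-N-methyl-1,2,3,4-tetrahydronaphthalene-1-carboxamide F4. Acyl substitution with lithium acetylide 11 (THF, −78 → 0 °C) then gives ynone 13 directly; the chelated tetrahedral intermediate releases the ketone only on quench.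

Step 11 (asymmetric transfer hydrogenation of 13). The risk is epimerisation of the doubly activated C1–H in the ynone, or an eroded dr in a mismatched case. The fallback sets out from 12 and comes back at 14, and it avoids the ynone altogether. The two C1′ epimers of 12 are separated by chromatography; the (1′R)-epimer is 14 itself. The other epimer, (1S)-1-[(1R,2R)-2-[(tert-butyldimethylsilyl)oxy]-6,7-dimethoxy-1,2,3,4-tetrahydronaphthalen-1-yl]-3-(4-{[tri(propan-2-yl)silyl]oxy}phenyl)prop-2-yn-1-ol F5, is inverted by Mitsunobu esterification (4-nitrobenzoic acid, PPh3, DIAD, toluene, 0 °C → rt). This gives the inverted ester (1R)-1-[(1R,2R)-2-[(tert-butyldimethylsilyl)oxy]-6,7-dimethoxy-1,2,3,4-tetrahydronaphthalen-1-yl]-3-(4-{[tri(propan-2-yl)silyl]oxy}phenyl)prop-2-yn-1-yl 4-nitrobenzoate F6, which is methanolysed (K2CO3, MeOH, 0 °C) to 14.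

**Further compounds**
F1 | step 2 | racemic cis methyl 2-hydroxy-6,7-dimethoxy-1,2,3,4-tetrahydronaphthalene-1-carboxylate (1:1 mixture of the (1S,2R) and (1R,2S) enantiomers) | COc1cc2c(cc1OC)[C@H](C(=O)OC)[C@H](O)CC2.COc1cc2c(cc1OC)[C@@H](C(=O)OC)[C@@H](O)CC2
F2 | step 2 | methyl (1S,2R)-2-acetoxy-6,7-dimethoxy-1,2,3,4-tetrahydronaphthalene-1-carboxylate | COc1cc2c(cc1OC)[C@H](C(=O)OC)[C@H](OC(C)=O)CC2
F3 | step 9 | (1S,2R)-2-hydroxy-N,6,7-trimethoxy-N-methyl-1,2,3,4-tetrahydronaphthalene-1-carboxamide | COc1cc2c(cc1OC)[C@H](C(=O)N(C)OC)[C@H](O)CC2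
F4 | step 9 | (1S,2R)-2-[(tert-butyldimethylsilyl)oxy]-N,6,7-trimethoxy-N-methyl-1,2,3,4-tetrahydronaphthalene-1-carboxamide | COc1cc2c(cc1OC)[C@H](C(=O)N(C)OC)[C@H](O[Si](C)(C)C(C)(C)C)CC2
F5 | step 11 | (1S)-1-[(1R,2R)-2-[(tert-butyldimethylsilyl)oxy]-6,7-dimethoxy-1,2,3,4-tetrahydronaphthalen-1-yl]-3-(4-{[tri(propan-2-yl)silyl]oxy}phenyl)prop-2-yn-1-ol | COc1cc2c(cc1OC)[C@H]([C@H](O)C#Cc1ccc(O[Si](C(C)C)(C(C)C)C(C)C)cc1)[C@H](O[Si](C)(C)C(C)(C)C)CC2
F6 | step 11 | (1R)-1-[(1R,2R)-2-[(tert-butyldimethylsilyl)oxy]-6,7-dimethoxy-1,2,3,4-tetrahydronaphthalen-1-yl]-3-(4-{[tri(propan-2-yl)silyl]oxy}phenyl)prop-2-yn-1-yl 4-nitrobenzoate | COc1cc2c(cc1OC)[C@H]([C@@H](OC(=O)c1ccc(cc1)[N+](=O)[O-])C#Cc1ccc(O[Si](C(C)C)(C(C)C)C(C)C)cc1)[C@H](O[Si](C)(C)C(C)(C)C)CC2
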